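(The numbers in the tables come from a simulation for an exercise, noise included.)

We count each flask in minutes at −20 °C, and we need two times: the life of the starting material, and the working time it gets in the flask.

| flask | starting material | coupling partner | free catalyst | temperature | remark | time |
|---|---|---|---|---|---|---|
| violet | 0.50 mM | 1.8 equiv | 1 mol% | −25 °C | run made earlier |  |
| green | 0.70 mM | 1.8 equiv | 1 mol% | −14 °C | run made earlier |  |
| amber | 1.1 mM | 1.8 equiv | 1 mol% | −25 °C | run made earlier |  |
| teal | 0.50 mM | 1.8 equiv | 2 mol% | −14 °C | run made earlier |  |
| epsilon | 0.50 mM (fed, over 2.0 min) | 1.80 equiv | 1 mol% | −20 °C | all else is in the flask from the start; the feed brings no volume worth counting | 5.0 min |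
| delta | 0.50 mM | 1.80 equiv | 1 mol% | −20 °C | everything together at the start | 5.0 min |
| zeta | 0.50 mM | 1.80 equiv | 1 mol% |  | everything together at the start at −40 °C, warmed to −20 °C at 2.0 min | 5.0 min |
| alpha | 0.50 mM (fed, over 2.0 min) | 1.80 equiv | 1 mol% |  | the addition at −40 °C, then warmed to −20 °C; the feed brings no volume worth counting | 5.0 min |
| beta | 0.50 mM (in portions, 2, over 2.0 min) | 1.80 equiv | 1 mol% | −20 °C | first portion at the start, last at 2.0 min | 5.0 min |

- violet (time / min: target / %, starting material / %): 0.250: 8.4, 93.4; 0.417: 10.6, 88.2; 0.667: 15.6, 84.1; 1.00: 23.0, 72.3; 2.00: 43.0, 58.5; 3.00: 54.7, 43.0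
- green (time / min: target / %, starting material / %): 0.833: 41.2, 58.8; 1.50: 60.4, 38.8; 2.50: 77.8, 22.3; 3.00: 82.1, 16.9; 4.00: 89.0, 7.8; 5.00: 92.0, 7.2
- amber (time / min: target / %, starting material / %): 0.417: 21.8, 76.7; 0.667: 33.9, 65.0; 1.00: 48.0, 53.4; 2.00: 76.3, 25.6; 3.00: 88.5, 11.5; 5.00: 96.6, 2.5
- teal (time / min: target / %, starting material / %): 0.417: 29.7, 71.1; 1.33: 63.2, 34.4; 2.50: 85.3, 15.2; 4.00: 92.6, 7.2; 5.00: 96.2, 3.1

(each reading ± 1 percentage point)

- the best flask by amount of target, in percent of the starting material charged; "all alike" if 1.5 percentage points covers them all (epsilon / delta / zeta / alpha / beta / all alike)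
- amount of target at the end, in percent of the starting material charged, epsilon
- amount of target at the end, in percent of the starting material charged, delta
- amount of target at the end, in percent of the starting material charged, zeta
- amount of target at the end, in percent of the starting material charged, alpha
- amount of target at the end, in percent of the starting material charged, beta

- a species is counted by the starting material in it: one spent catalyst counts as two
- the numbers in the tables scatter with a standard deviation of 1 percentage point
- steps under discussion: starting material + free catalyst <-> catalyst intermediate A; coupling partner + catalyst intermediate A <-> catalyst intermediate B; catalyst intermediate B -> free catalyst + target; starting material + catalyst intermediate A -> spent catalyst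

1. Near its half-way point, at 3.00 min, violet has 43.0 % of its starting material left. That gives a life of 3.55 min, if the fraction left falls in a first-order way (pseudo-first-order).

2. Amber, also near half-way and equally cold, holds 2.20 times the catalyst of violet, with the same factor on starting material and coupling partner, and its life of 1.59 min is shorter by a factor of 2.23. So we assume that the life goes inversely with the amount of catalyst, though amber does not separate the catalyst from the other two charges.

3. Teal at −14 °C reads 1.25 min with 2 mol%, which on that assumption means 2.49 min with 1 mol%.

4. Going from violet to teal on a log scale, we get 3.03 min at −20 °C. This life, the time in which the fraction left falls to 0.368 of itself, is the quantity we carry. Stretching the same line beyond the runs gives 5.77 min at −40 °C, which is less sure.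

5. On this first-order reckoning, the working time over the life gives our estimate of the target. Delta works for 5.0 min, which gives 80.8 %.

6. In epsilon and beta the starting material arrives 1.00 min late on average, so they work 4.00 min and give 73.3 %.

7. A cold minute counts as 0.525 of a warm one. Zeta works 4.05 min, giving 73.7 %. Alpha works 3.52 min, giving 68.7 %. Delta has the longest working time, so we put it first.

8. The forecast gives delta 81 %, epsilon 74 %, beta 73 %, zeta 73 % and alpha 69 %, with delta best, slightly apart from ours at epsilon and zeta, and says “Slow feeding only wastes time”.

    starting material + free catalyst ⇌ catalyst intermediate A (K = 690 /M, k = 5400 /M/s, Ea = 18.0 kJ/mol, ΔH = −25.0 kJ/mol)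
    coupling partner + catalyst intermediate A ⇌ catalyst intermediate B (K = 22000 /M, k = 4300 /M/s, Ea = 32.0 kJ/mol, ΔH = −57.0 kJ/mol)
    catalyst intermediate B → free catalyst + target (k = 3.60 /s, Ea = 54.0 kJ/mol)
    starting material + catalyst intermediate A → spent catalyst (k = 13.0 /M/s, Ea = 48.0 kJ/mol)
    (constants at −20 °C)

The flasks end at delta 78.3 %, epsilon 72.4 %, beta 71.8 %, zeta 69.3 % and alpha 66.9 %, with delta best; our delta stood 2.5 percentage points above. In delta at 5.00 min, catalyst intermediate A has a half-life of 0.32 s by the forward step to catalyst intermediate B alone, far shorter than the 1.8 min of its loss to spent catalyst, reckoned with the other concentrations as charged. Spent catalyst then stands at 10.4 % of the catalyst charged. Delta read at 80 s, where our life gives 35.6 %, holds 35.9 % target.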